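**Plan**

- Retrosynthesis: after removal of the benzyl ethers, the lower pyran ring is cut at C4–C4a together with the C3–O bond of an epoxide. This unravels the lower unit to a Z-enol ether on the middle unit's 4β-oxygen that carries an aryl ether stereocentre.
- Enabling feature: in the lower flavan unit the C3 hydroxyl and the C4 ether oxygen are cis, and C4 is bonded to C4a of the electron-rich ring A. That is the pattern left when the ortho carbon of a 3,5-dioxygenated aryl ether opens the acetal carbon of an epoxidised Z-enol ether with inversion.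
- Further cuts, in order: the enol ether C(sp2)–O bond (copper-catalysed vinylation of the dimer 4β-ol with a Z-vinyl iodide), the aryl ether O1–C2 bond of the small fragment (Mitsunobu), and the C4–C8 interflavan bond (flavan-4-yl cation chemistry).
- Forward: epicatechin → perbenzyl monomer → 4β→8 dimer → dimer 4β-ol; aldehyde → resolved propargylic alcohol → aryl ether → Z-vinyl iodide; union; closure of the lower pyran ring; hydrogenolysis.
- Stereochemistry: upper and middle C2/C3 come from (−)-epicatechin, and both of their C4 centres from attack anti to the 3-benzyloxy group. Lower C2 comes from lipase resolution plus Mitsunobu inversion. Lower C3 and C4 come from face-selective epoxidation of the Z-enol ether and inversion at the acetal carbon.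

Key step: step 12

Remark: flavan locants are used throughout; the three flavan units are called upper, middle and lower in the order of the target SMILES, and the lower unit is the 2S, all-cis (ent-epicatechin-type) unit.

**Step 1**
Reactants: 1 (−)-epicatechin
Product: 2 5,7,3',4'-tetra-O-benzyl-(−)-epicatechin
Conditions: BnBr (4.4 equiv), K2CO3, DMF, 0 °C → rt
Reagents that add atoms: benzyl bromide, BrCc1ccccc1
Why: Williamson etherification of the four phenols, which K2CO3 deprotonates while the secondary 3-hydroxyl stays free; no stereocentre is touched.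

**Step 2**
Reactants: 2 5,7,3',4'-tetra-O-benzyl-(−)-epicatechin
Product: 3 3,5,7,3',4'-penta-O-benzyl-(−)-epicatechin
Conditions: NaH, BnBr, DMF, 0 °C → rt
Reagents that add atoms: benzyl bromide, BrCc1ccccc1
Why: Williamson etherification of the sodium alkoxide of the 3-hydroxyl, with C2 and C3 keeping the (2R,3R) configuration of the natural product.

**Step 3**
Reactants: 3 3,5,7,3',4'-penta-O-benzyl-(−)-epicatechin
Product: 4 3,5,7,3',4'-penta-O-benzyl-4β-(2-ethoxyethoxy)epicatechin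
Conditions: DDQ (2 equiv), 2-ethoxyethanol (5 equiv), CH2Cl2, rt
Reagents that add atoms: 2-ethoxyethanol, CCOCCO
Why: DDQ benzylic oxidation, in which hydride abstraction from C4 gives the ring A-stabilised flavan-4-yl cation and the alcohol adds on the β-face, anti to the axial 3-benzyloxy group, setting the 3,4-trans centre.

**Step 4**
Reactants: 4 3,5,7,3',4'-penta-O-benzyl-4β-(2-ethoxyethoxy)epicatechin and 3 3,5,7,3',4'-penta-O-benzyl-(−)-epicatechin (3 equiv)
Product: 5 deca-O-benzyl-epicatechin-(4β→8)-epicatechin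
Conditions: TMSOTf (0.2 equiv), CH2Cl2, −78 °C
Reagents that add atoms: none
Why: Friedel–Crafts alkylation of C8 of 3 (the more nucleophilic and less hindered ring A position of a benzylated flavan) by the flavan-4-yl cation released from 4, with attack anti to the 3-benzyloxy group setting the 4β centre and the excess of 3 suppressing chain growth.

**Step 5**
Reactants: 5 deca-O-benzyl-epicatechin-(4β→8)-epicatechin
Product: 6 deca-O-benzyl-epicatechin-(4β→8)-epicatechin-4β-ol (hydroxyl on C4 of the 8-linked unit, trans to its 3-benzyloxy group)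
Conditions: DDQ (1.3 equiv), CH2Cl2/H2O (10:1), 0 °C → rt
Reagents that add atoms: water, O
Why: DDQ benzylic oxidation with water as the trap, which should be confined to the 8-linked unit because only its C4 carries a pseudo-axial hydrogen aligned with ring A (the upper C4–H lies quasi-equatorial beside the quasi-axial aryl group), water again entering anti to the 3-benzyloxy group.

**Step 6**
Reactants: 7 3,4-bis(benzyloxy)benzaldehyde
Product: 8 rac-1-[3,4-bis(benzyloxy)phenyl]prop-2-yn-1-ol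
Conditions: HC≡CMgBr (1.5 equiv), THF, 0 °C; aq. NH4Cl
Reagents that add atoms: ethynylmagnesium bromide, C#C[Mg]Br
Why: Grignard 1,2-addition of the acetylide to the aldehyde, giving the racemic carbinol that is resolved in the next step.

**Step 7**
Reactants: 8 rac-1-[3,4-bis(benzyloxy)phenyl]prop-2-yn-1-ol
Product: 9 (S)-1-[3,4-bis(benzyloxy)phenyl]prop-2-yn-1-ol
Conditions: Novozym 435 (immobilised Candida antarctica lipase B), vinyl acetate, toluene, 30 °C, stopped just past half conversion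
Reagents that add atoms: none
Why: Lipase-catalysed kinetic resolution by transesterification, in which the usual enantiopreference for secondary alcohols (aryl as large, ethynyl as medium group) should acetylate the R enantiomer and leave the S alcohol for separation.

**Step 8**
Reactants: 9 (S)-1-[3,4-bis(benzyloxy)phenyl]prop-2-yn-1-ol and 10 3,5-bis(benzyloxy)phenol
Product: 11 (R)-1-[3,4-bis(benzyloxy)phenyl]prop-2-yn-1-yl 3,5-bis(benzyloxy)phenyl ether
Conditions: PPh3, DIAD, toluene, −20 °C → rt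
Reagents that add atoms: none
Why: Mitsunobu etherification, in which the phenoxide displaces the oxyphosphonium group in an SN2 step with inversion, turning the S carbinol into the R aryl ether that becomes C2 of the lower unit.

**Step 9**
Reactants: 11 (R)-1-[3,4-bis(benzyloxy)phenyl]prop-2-yn-1-yl 3,5-bis(benzyloxy)phenyl ether
Product: 13 (S)-3-iodo-1-[3,4-bis(benzyloxy)phenyl]prop-2-yn-1-yl 3,5-bis(benzyloxy)phenyl ether, via lithium acetylide 12 (not isolated)
Conditions: n-BuLi (1.05 equiv), THF, −78 °C; then I2 (1.1 equiv), −78 °C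
Reagents that add atoms: iodine, II
Why: Deprotonation of the terminal alkyne and iodination of the acetylide at low temperature, which spares the electron-rich rings; the stereocentre is untouched and only its descriptor changes with the new priorities.

**Step 10**
Reactants: 13 (S)-3-iodo-1-[3,4-bis(benzyloxy)phenyl]prop-2-yn-1-yl 3,5-bis(benzyloxy)phenyl ether
Product: 14 (R,Z)-3-iodo-1-[3,4-bis(benzyloxy)phenyl]prop-2-en-1-yl 3,5-bis(benzyloxy)phenyl ether
Conditions: 2-nitrobenzenesulfonylhydrazide, Et3N, THF/i-PrOH, rt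
Reagents that add atoms: none
Why: Diimide reduction of the iodoalkyne, a concerted syn transfer of two hydrogens that gives the Z-vinyl iodide and leaves benzyl ethers and the C–I bond alone.

**Step 11**
Reactants: 6 deca-O-benzyl-epicatechin-(4β→8)-epicatechin-4β-ol and 14 (R,Z)-3-iodo-1-[3,4-bis(benzyloxy)phenyl]prop-2-en-1-yl 3,5-bis(benzyloxy)phenyl ether (2 equiv)
Product: 15 deca-O-benzyl dimer 4β-O-[(1Z,3R)-3-[3,4-bis(benzyloxy)phenyl]-3-[3,5-bis(benzyloxy)phenoxy]prop-1-en-1-yl] ether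
Conditions: CuI (20 mol %), 3,4,7,8-tetramethyl-1,10-phenanthroline (40 mol %), Cs2CO3, 4 Å MS, toluene, 80 °C
Reagents that add atoms: none
Why: Copper-catalysed Ullmann-type C–O coupling of a secondary alcohol with a vinyl iodide, which proceeds with retention of alkene geometry, so the Z-enol ether and the preformed aryl ether stereocentre arrive intact without strong base or ynol ethers on the dimer.

**Step 12**
Reactants: 15 deca-O-benzyl dimer 4β-O-[(1Z,3R)-3-[3,4-bis(benzyloxy)phenyl]-3-[3,5-bis(benzyloxy)phenoxy]prop-1-en-1-yl] ether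
Product: 17 tetradeca-O-benzyl trimer with free lower 3-hydroxyl, via epoxy acetal 16 (not isolated)
Conditions: DMDO (1.2 equiv, acetone), CH2Cl2, 4 Å MS, −78 °C; then ZnCl2 (0.2 equiv, Et2O), −78 → −30 °C; Et3N quench
Reagents that add atoms: dimethyldioxirane, CC1(C)OO1
Why: Proposed new method: DMDO should transfer oxygen to the electron-rich Z-enol ether far faster than to any arene or benzyl ether, giving cis-epoxy acetal 16, whose acetal carbon C4 is then attacked from the rear by the ortho carbon of the tethered 3,5-bis(benzyloxy)phenyl ether while ZnCl2 holds the departing oxygen, a Friedel–Crafts alkylation with SN2 character that ends by rearomatisation; the closest known reactions are the DMDO epoxidation of glycals with ZnCl2-assisted opening at the anomeric carbon with inversion, and the epoxide–arene cyclisations that give chroman-3-ols. The lower pyran ring closes in the 6-endo mode and not 5-exo because only C4 is an acetal carbon able to carry oxocarbenium character, and the two ortho positions of the symmetric arene are equivalent. C3 is set by the face of epoxidation: allylic 1,3-strain in the Z-alkene turns the C2–H into the alkene plane, the 3,4-bis(benzyloxy)phenyl group blocks one face and the oxidant should enter past the small aryloxy oxygen, which places the new C3–O bond cis to the C2 aryl group. C4 is set by inversion, and anti opening of a cis-epoxide leaves the C3 hydroxyl and the C4 ether oxygen cis. The step needs the middle unit's C4–O bond and the benzylic aryl ether to stay un-ionised, which the weak, substoichiometric Lewis acid, the low temperature and the non-polar solvent are chosen to secure.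

**Step 13**
Reactants: 17 tetradeca-O-benzyl trimer with free lower 3-hydroxyl
Product: 18 CNP0310719.1
Conditions: H2 (1 atm), Pd(OH)2/C, THF/MeOH/H2O, rt
Reagents that add atoms: none
Why: Catalytic hydrogenolysis of the twelve aryl and two alkyl benzyl ethers in a neutral medium, where the hindered secondary C4–O–C4 ether and the ring C2–O1 bonds should be cleaved much more slowly than primary benzyl ethers and no acid is present to ionise them.

**Compound list**

1 | (−)-epicatechin | Oc1cc(O)c2c(c1)O[C@H](c1ccc(O)c(O)c1)[C@H](O)C2 | starting material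
2 | 5,7,3',4'-tetra-O-benzyl-(−)-epicatechin | O(Cc9ccccc9)c1cc(OCc9ccccc9)c2c(c1)O[C@H](c1ccc(OCc9ccccc9)c(OCc9ccccc9)c1)[C@H](O)C2 | intermediate
3 | 3,5,7,3',4'-penta-O-benzyl-(−)-epicatechin | O(Cc9ccccc9)c1cc(OCc9ccccc9)c2c(c1)O[C@H](c1ccc(OCc9ccccc9)c(OCc9ccccc9)c1)[C@H](OCc9ccccc9)C2 | intermediate
4 | 3,5,7,3',4'-penta-O-benzyl-4β-(2-ethoxyethoxy)epicatechin | O(Cc9ccccc9)c1cc(OCc9ccccc9)c2c(c1)O[C@H](c1ccc(OCc9ccccc9)c(OCc9ccccc9)c1)[C@H](OCc9ccccc9)[C@H]2OCCOCC | intermediate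
5 | deca-O-benzyl-epicatechin-(4β→8)-epicatechin | O(Cc9ccccc9)c1cc(OCc9ccccc9)c2c(c1)O[C@H](c1ccc(OCc9ccccc9)c(OCc9ccccc9)c1)[C@H](OCc9ccccc9)[C@H]2c1c(OCc9ccccc9)cc(OCc9ccccc9)c2c1O[C@H](c1ccc(OCc9ccccc9)c(OCc9ccccc9)c1)[C@H](OCc9ccccc9)C2 | intermediate
6 | deca-O-benzyl-epicatechin-(4β→8)-epicatechin-4β-ol | O(Cc9ccccc9)c1cc(OCc9ccccc9)c2c(c1)O[C@H](c1ccc(OCc9ccccc9)c(OCc9ccccc9)c1)[C@H](OCc9ccccc9)[C@H]2c1c(OCc9ccccc9)cc(OCc9ccccc9)c2c1O[C@H](c1ccc(OCc9ccccc9)c(OCc9ccccc9)c1)[C@H](OCc9ccccc9)[C@H]2O | intermediate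
7 | 3,4-bis(benzyloxy)benzaldehyde | O=Cc1ccc(OCc2ccccc2)c(OCc2ccccc2)c1 | starting material
8 | rac-1-[3,4-bis(benzyloxy)phenyl]prop-2-yn-1-ol | C#CC(O)c1ccc(OCc2ccccc2)c(OCc2ccccc2)c1 | intermediate
9 | (S)-1-[3,4-bis(benzyloxy)phenyl]prop-2-yn-1-ol | C#C[C@H](O)c1ccc(OCc2ccccc2)c(OCc2ccccc2)c1 | intermediate
10 | 3,5-bis(benzyloxy)phenol | Oc1cc(OCc2ccccc2)cc(OCc2ccccc2)c1 | starting material
11 | (R)-1-[3,4-bis(benzyloxy)phenyl]prop-2-yn-1-yl 3,5-bis(benzyloxy)phenyl ether | C#C[C@H](c1ccc(OCc2ccccc2)c(OCc2ccccc2)c1)Oc1cc(OCc2ccccc2)cc(OCc2ccccc2)c1 | intermediate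
12 | lithium acetylide of 11 | [Li]C#C[C@H](c1ccc(OCc2ccccc2)c(OCc2ccccc2)c1)Oc1cc(OCc2ccccc2)cc(OCc2ccccc2)c1 | intermediate (not isolated)
13 | (S)-3-iodo-1-[3,4-bis(benzyloxy)phenyl]prop-2-yn-1-yl 3,5-bis(benzyloxy)phenyl ether | IC#C[C@H](c1ccc(OCc2ccccc2)c(OCc2ccccc2)c1)Oc1cc(OCc2ccccc2)cc(OCc2ccccc2)c1 | intermediate
14 | (R,Z)-3-iodo-1-[3,4-bis(benzyloxy)phenyl]prop-2-en-1-yl 3,5-bis(benzyloxy)phenyl ether | I/C=C\[C@H](c1ccc(OCc2ccccc2)c(OCc2ccccc2)c1)Oc1cc(OCc2ccccc2)cc(OCc2ccccc2)c1 | intermediate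
15 | deca-O-benzyl dimer 4β-O-[(1Z,3R)-3-[3,4-bis(benzyloxy)phenyl]-3-[3,5-bis(benzyloxy)phenoxy]prop-1-en-1-yl] ether (key-step precursor) | O(Cc9ccccc9)c1cc(OCc9ccccc9)c2c(c1)O[C@H](c1ccc(OCc9ccccc9)c(OCc9ccccc9)c1)[C@H](OCc9ccccc9)[C@H]2c1c(OCc9ccccc9)cc(OCc9ccccc9)c2c1O[C@H](c1ccc(OCc9ccccc9)c(OCc9ccccc9)c1)[C@H](OCc9ccccc9)[C@H]2O/C=C\[C@H](c1ccc(OCc9ccccc9)c(OCc9ccccc9)c1)Oc1cc(OCc9ccccc9)cc(OCc9ccccc9)c1 | intermediate
16 | cis-epoxy acetal of 15 (oxirane oxygen on the face anti to the C2 aryl group) | O(Cc9ccccc9)c1cc(OCc9ccccc9)c2c(c1)O[C@H](c1ccc(OCc9ccccc9)c(OCc9ccccc9)c1)[C@H](OCc9ccccc9)[C@H]2c1c(OCc9ccccc9)cc(OCc9ccccc9)c2c1O[C@H](c1ccc(OCc9ccccc9)c(OCc9ccccc9)c1)[C@H](OCc9ccccc9)[C@H]2O[C@@H]1O[C@@H]1[C@H](c1ccc(OCc9ccccc9)c(OCc9ccccc9)c1)Oc1cc(OCc9ccccc9)cc(OCc9ccccc9)c1 | intermediate (not isolated)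
17 | tetradeca-O-benzyl trimer, lower unit (2S)-2,3-cis-3,4-cis with free 3-hydroxyl (key-step product) | O(Cc9ccccc9)c1cc(OCc9ccccc9)c2c(c1)O[C@H](c1ccc(OCc9ccccc9)c(OCc9ccccc9)c1)[C@H](OCc9ccccc9)[C@H]2c1c(OCc9ccccc9)cc(OCc9ccccc9)c2c1O[C@H](c1ccc(OCc9ccccc9)c(OCc9ccccc9)c1)[C@H](OCc9ccccc9)[C@H]2O[C@H]1c2c(OCc9ccccc9)cc(OCc9ccccc9)cc2O[C@@H](c2ccc(OCc9ccccc9)c(OCc9ccccc9)c2)[C@H]1O | intermediate
18 | CNP0310719.1 | Oc1cc(O)c2c(c1)O[C@H](c1ccc(O)c(O)c1)[C@H](O)[C@H]2c1c(O)cc(O)c2c1O[C@H](c1ccc(O)c(O)c1)[C@H](O)[C@H]2O[C@H]1c2c(O)cc(O)cc2O[C@@H](c2ccc(O)c(O)c2)[C@H]1O | target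

**Count**

Total steps: 13. Longest linear sequence: 8 steps (steps 1, 2, 3, 4, 5, 11, 12, 13 from (−)-epicatechin; the fragment branch, steps 6–10 then 11–13, is equally long).

**Steps most likely to fail**

Step 12 (proposed new method). Two processes may defeat it. The oxidant may add to the alkene face next to the aryl group, because an electrostatic preference for the face away from the allylic oxygen opposes the steric bias. More probably, the neutral arene may be too slow, so that the Lewis acid-assisted epoxy acetal drifts into a free oxocarbenium ion that loses the middle unit as its C4 cation, rearranges, or closes without inversion. The fallback answers the second process and not the first: it turns the arene into an aryl-metal nucleophile, so the ring closes under basic conditions by known chemistry. It sets out from 9 and 10. Phenol 10 is brominated (NBS, CH2Cl2, −78 °C) to 2-bromo-3,5-bis(benzyloxy)phenol F1, separated from its 4-bromo isomer. Mitsunobu reaction of 9 with F1 gives the bromo aryl propargyl ether F2. Iodination (I2, morpholine, toluene) gives the iodoalkyne F3, and diimide reduction the Z-vinyl iodide F4. CuI-catalysed coupling of F4 with 6, in which the hindered aryl bromide should stay inert, gives the bromo enol ether F5. DMDO at −78 °C gives the bromo epoxy acetal F6. After cold removal of the volatiles, t-BuLi (2 equiv, THF, −78 °C) exchanges bromine for lithium, and the aryllithium F7 opens the epoxide at the acetal carbon with inversion, as aryl-metal reagents do with 1,2-anhydro sugars (a Parham-type cyclisation in which no oxocarbenium ion can form). Protonation gives 17, where the route is rejoined.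

Step 11. Carbon–oxygen bond formation at the hindered, peri-flanked secondary alkoxide may be too slow, leaving time for dehydroiodination of 14 or for aromatic Claisen rearrangement of the product at 80 °C. The fallback builds the enol ether outward from the oxygen at or below room temperature, setting out from 6. KH and trichloroethylene in THF (alkoxide addition to dichloroacetylene formed in the flask) give the (E)-1,2-dichlorovinyl ether F8. n-BuLi (2.5 equiv, −78 °C) converts it into the lithium alkoxyacetylide F9, which adds to aldehyde 7 to give the carbinols F10 as both epimers. MnO2 oxidises them to the ynone F11. (R)-Alpine-Borane, for which the alkynyl group is the small substituent, reduces F11 to the R carbinol F12. Mitsunobu reaction with 10 gives the alkynyl aryl ether F13 with inversion. Semi-hydrogenation over Pd/CaCO3 poisoned with Pb(OAc)2 (quinoline, rt) gives 15, where the route is rejoined.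

Step 8. Ionisation of the oxyphosphonium intermediate of this electron-rich benzylic and propargylic alcohol would erode the configuration and open the way to C-alkylation of the phenol. The fallback replaces resolution and SN2 displacement by a catalytic enantioconvergent substitution, setting out from 8. Acetylation (Ac2O, pyridine) gives the racemic acetate F14. Copper-catalysed enantioselective propargylic etherification with 10 (CuOTf·½C6H6, Ph-pybox, i-Pr2NEt, low temperature) runs through a copper allenylidene common to both enantiomers; the ligand antipode is chosen for the R ether. This gives 11, where the route is rejoined, and step 7 is then not needed.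

**Further compounds**

F1 | step 12 | 2-bromo-3,5-bis(benzyloxy)phenol | Oc1cc(OCc2ccccc2)cc(OCc2ccccc2)c1Br
F2 | step 12 | (R)-1-[3,4-bis(benzyloxy)phenyl]prop-2-yn-1-yl 2-bromo-3,5-bis(benzyloxy)phenyl ether | C#C[C@H](c1ccc(OCc2ccccc2)c(OCc2ccccc2)c1)Oc1cc(OCc2ccccc2)cc(OCc2ccccc2)c1Br
F3 | step 12 | (S)-3-iodo-1-[3,4-bis(benzyloxy)phenyl]prop-2-yn-1-yl 2-bromo-3,5-bis(benzyloxy)phenyl ether | IC#C[C@H](c1ccc(OCc2ccccc2)c(OCc2ccccc2)c1)Oc1cc(OCc2ccccc2)cc(OCc2ccccc2)c1Br
F4 | step 12 | (R,Z)-3-iodo-1-[3,4-bis(benzyloxy)phenyl]prop-2-en-1-yl 2-bromo-3,5-bis(benzyloxy)phenyl ether | I/C=C\[C@H](c1ccc(OCc2ccccc2)c(OCc2ccccc2)c1)Oc1cc(OCc2ccccc2)cc(OCc2ccccc2)c1Br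
F5 | step 12 | 2-bromoaryl analogue of enol ether 15 | O(Cc9ccccc9)c1cc(OCc9ccccc9)c2c(c1)O[C@H](c1ccc(OCc9ccccc9)c(OCc9ccccc9)c1)[C@H](OCc9ccccc9)[C@H]2c1c(OCc9ccccc9)cc(OCc9ccccc9)c2c1O[C@H](c1ccc(OCc9ccccc9)c(OCc9ccccc9)c1)[C@H](OCc9ccccc9)[C@H]2O/C=C\[C@H](c1ccc(OCc9ccccc9)c(OCc9ccccc9)c1)Oc1cc(OCc9ccccc9)cc(OCc9ccccc9)c1Br
F6 | step 12 | 2-bromoaryl analogue of epoxy acetal 16 | O(Cc9ccccc9)c1cc(OCc9ccccc9)c2c(c1)O[C@H](c1ccc(OCc9ccccc9)c(OCc9ccccc9)c1)[C@H](OCc9ccccc9)[C@H]2c1c(OCc9ccccc9)cc(OCc9ccccc9)c2c1O[C@H](c1ccc(OCc9ccccc9)c(OCc9ccccc9)c1)[C@H](OCc9ccccc9)[C@H]2O[C@@H]1O[C@@H]1[C@H](c1ccc(OCc9ccccc9)c(OCc9ccccc9)c1)Oc1cc(OCc9ccccc9)cc(OCc9ccccc9)c1Br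
F7 | step 12 | 2-lithioaryl epoxy acetal from F6 | O(Cc9ccccc9)c1cc(OCc9ccccc9)c2c(c1)O[C@H](c1ccc(OCc9ccccc9)c(OCc9ccccc9)c1)[C@H](OCc9ccccc9)[C@H]2c1c(OCc9ccccc9)cc(OCc9ccccc9)c2c1O[C@H](c1ccc(OCc9ccccc9)c(OCc9ccccc9)c1)[C@H](OCc9ccccc9)[C@H]2O[C@@H]1O[C@@H]1[C@H](c1ccc(OCc9ccccc9)c(OCc9ccccc9)c1)Oc1cc(OCc9ccccc9)cc(OCc9ccccc9)c1[Li]
F8 | step 11 | (E)-1,2-dichlorovinyl ether of 6 | O(Cc9ccccc9)c1cc(OCc9ccccc9)c2c(c1)O[C@H](c1ccc(OCc9ccccc9)c(OCc9ccccc9)c1)[C@H](OCc9ccccc9)[C@H]2c1c(OCc9ccccc9)cc(OCc9ccccc9)c2c1O[C@H](c1ccc(OCc9ccccc9)c(OCc9ccccc9)c1)[C@H](OCc9ccccc9)[C@H]2O/C(Cl)=C\Cl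
F9 | step 11 | lithium alkoxyacetylide of 6 | O(Cc9ccccc9)c1cc(OCc9ccccc9)c2c(c1)O[C@H](c1ccc(OCc9ccccc9)c(OCc9ccccc9)c1)[C@H](OCc9ccccc9)[C@H]2c1c(OCc9ccccc9)cc(OCc9ccccc9)c2c1O[C@H](c1ccc(OCc9ccccc9)c(OCc9ccccc9)c1)[C@H](OCc9ccccc9)[C@H]2OC#C[Li]
F10 | step 11 | 3-(dimer-4β-yloxy)-1-[3,4-bis(benzyloxy)phenyl]prop-2-yn-1-ol, both carbinol epimers | O(Cc9ccccc9)c1cc(OCc9ccccc9)c2c(c1)O[C@H](c1ccc(OCc9ccccc9)c(OCc9ccccc9)c1)[C@H](OCc9ccccc9)[C@H]2c1c(OCc9ccccc9)cc(OCc9ccccc9)c2c1O[C@H](c1ccc(OCc9ccccc9)c(OCc9ccccc9)c1)[C@H](OCc9ccccc9)[C@H]2OC#CC(O)c1ccc(OCc9ccccc9)c(OCc9ccccc9)c1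
F11 | step 11 | 3-(dimer-4β-yloxy)-1-[3,4-bis(benzyloxy)phenyl]prop-2-yn-1-one | O(Cc9ccccc9)c1cc(OCc9ccccc9)c2c(c1)O[C@H](c1ccc(OCc9ccccc9)c(OCc9ccccc9)c1)[C@H](OCc9ccccc9)[C@H]2c1c(OCc9ccccc9)cc(OCc9ccccc9)c2c1O[C@H](c1ccc(OCc9ccccc9)c(OCc9ccccc9)c1)[C@H](OCc9ccccc9)[C@H]2OC#CC(=O)c1ccc(OCc9ccccc9)c(OCc9ccccc9)c1
F12 | step 11 | (R)-3-(dimer-4β-yloxy)-1-[3,4-bis(benzyloxy)phenyl]prop-2-yn-1-ol | O(Cc9ccccc9)c1cc(OCc9ccccc9)c2c(c1)O[C@H](c1ccc(OCc9ccccc9)c(OCc9ccccc9)c1)[C@H](OCc9ccccc9)[C@H]2c1c(OCc9ccccc9)cc(OCc9ccccc9)c2c1O[C@H](c1ccc(OCc9ccccc9)c(OCc9ccccc9)c1)[C@H](OCc9ccccc9)[C@H]2OC#C[C@H](O)c1ccc(OCc9ccccc9)c(OCc9ccccc9)c1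
F13 | step 11 | (S)-3-(dimer-4β-yloxy)-1-[3,4-bis(benzyloxy)phenyl]prop-2-yn-1-yl 3,5-bis(benzyloxy)phenyl ether | O(Cc9ccccc9)c1cc(OCc9ccccc9)c2c(c1)O[C@H](c1ccc(OCc9ccccc9)c(OCc9ccccc9)c1)[C@H](OCc9ccccc9)[C@H]2c1c(OCc9ccccc9)cc(OCc9ccccc9)c2c1O[C@H](c1ccc(OCc9ccccc9)c(OCc9ccccc9)c1)[C@H](OCc9ccccc9)[C@H]2OC#C[C@H](c1ccc(OCc9ccccc9)c(OCc9ccccc9)c1)Oc1cc(OCc9ccccc9)cc(OCc9ccccc9)c1
F14 | step 8 | rac-1-[3,4-bis(benzyloxy)phenyl]prop-2-yn-1-yl acetate | CC(=O)OC(C#C)c1ccc(OCc2ccccc2)c(OCc2ccccc2)c1
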